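**Retrosynthetic overview**

1. Numbering and feature: the carbocycle is C1–C10 (hydroxyls on C1 and C3, methyls on C4 and C10, Z-alkenes C4=C5 and C9=C10); the lactone oxygen sits on C6, C7 bears C11 (C12 carbonyl, C13 methylene) and C8 bears the angelate. C6 is both the γ-carbon of the butyrolactone ring (O, C6, C7, C11, C12) and the ring carbon bonded to alkenyl C5, so a carboxyl group on C6 of a malate-derived lactone can be spent as a traceless radical precursor for the C5–C6 bond, and its own configuration does not matter.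
2. Disconnection 1 (last skeletal bond, ten-membered ring): C5–C6, by nickel-electrocatalytic decarboxylative alkenylation of the C6 N-hydroxyphthalimide ester with the (Z)-C5 iodide within one molecule.
3. Disconnection 2: C8–C9, by Nozaki–Hiyama–Kishi addition of one end of a C2-symmetric bis(Z-iodoalkene) (C1–C5, C9, C10 and both methyls) to the C8 aldehyde of the lactone.
4. Building blocks: the lactone from dimethyl (S)-malate and tert-butyl bromoacetate, with the two carboxyls told apart through the cis-fused lactone anhydride; the bis-iodide from (3S,5S)-hepta-1,6-diyne-3,5-diol (two-directional Sharpless epoxidation, then epoxy chloride fragmentation) by two-directional anti-carbomagnesiation/iodination.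
5. Ring order: butyrolactone first (step 9), ten-membered carbocycle second (step 16); the C13 methylene, the angelate and desilylation follow.

Key step: step 16

Remarks: organometallic intermediates 8, 13 and 26 are drawn as monomers. The C11 configuration of 27 and 28 is left open because step 18 removes it. The L-(+)-tartrate Sharpless catalyst is taken to give the (2S,3S) epoxy alcohol at each end of 4.

**Route**

Step 1
Reactants: 1 prop-2-yn-1-ol; 2 4-chlorobut-2-yn-1-ol
Product: 3 hepta-2,5-diyne-1,7-diol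
Conditions: CuI, NaI, K2CO3, DMF, rt
Reagents that add atoms: none
Why: Copper-mediated coupling of a terminal alkyne with a propargylic halide (copper acetylide substitution on the iodide formed in situ) should give the skipped diyne without hydroxyl protection.

Step 2
Reactants: 3 hepta-2,5-diyne-1,7-diol
Product: 4 (2E,5E)-hepta-2,5-diene-1,7-diol
Conditions: LiAlH4, THF, 0 → 65 °C
Reagents that add atoms: none
Why: Alkoxyaluminate-directed trans-hydroalumination of each propargylic alcohol should give both E-allylic alcohols.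

Step 3
Reactants: 4 (2E,5E)-hepta-2,5-diene-1,7-diol
Product: 5 (2S,3S,5S,6S)-2,3:5,6-diepoxyheptane-1,7-diol
Conditions: Ti(OiPr)4 (20 mol %), L-(+)-diisopropyl tartrate (24 mol %), t-BuOOH, 4 Å MS, CH2Cl2, −20 °C
Reagents that add atoms: tert-butyl hydroperoxide CC(C)(C)OO
Why: Two-directional Sharpless asymmetric epoxidation sets (2S,3S) at each allylic alcohol under catalyst control, and a wrong-face event at one end leads to a separable diastereomer, not to the enantiomer.

Step 4
Reactants: 5 (2S,3S,5S,6S)-2,3:5,6-diepoxyheptane-1,7-diol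
Product: 6 (2R,3S,5S,6R)-1,7-dichloro-2,3:5,6-diepoxyheptane
Conditions: PPh3, CCl4, NaHCO3, reflux
Reagents that add atoms: carbon tetrachloride ClC(Cl)(Cl)Cl
Why: Appel chlorination of the primary alcohols under buffered conditions should leave the epoxides and their configuration untouched (descriptors at C2 and C6 change by priority only).

Step 5
Reactants: 6 (2R,3S,5S,6R)-1,7-dichloro-2,3:5,6-diepoxyheptane
Product: 7 (3S,5S)-hepta-1,6-diyne-3,5-diol
Conditions: n-BuLi (7 equiv), THF, −40 °C; NH4Cl aq
Reagents that add atoms: none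
Why: Base-induced fragmentation of 2,3-epoxy chlorides (Takano–Yadav propargylic alcohol synthesis: deprotonation next to chlorine, epoxide opening, then dehydrochlorination) should give both terminal alkynes, with the C3 and C5 carbinol centres carried over unchanged from the epoxides.

Step 6
Reactants: 7 (3S,5S)-hepta-1,6-diyne-3,5-diol
Product: 9 (1Z,3S,5S,6Z)-1,7-diiodo-2,6-dimethylhepta-1,6-diene-3,5-diol, via bis(alkenylmagnesium) dialkoxide 8 (not isolated)
Conditions: MeMgBr (7 equiv), CuI (0.3 equiv), THF, −20 → 20 °C; then I2, −30 → 0 °C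
Reagents that add atoms: methylmagnesium bromide C[Mg]Br; iodine II
Why: Copper-catalysed, alkoxide-directed anti-carbomagnesiation of terminal propargylic alcohols puts methyl on the internal carbon and magnesium on the terminal carbon cis to the carbinol carbon (five-membered chelate), and iodinolysis with retention should give both Z-iodoalkenes.

Step 7
Reactants: 9 (1Z,3S,5S,6Z)-1,7-diiodo-2,6-dimethylhepta-1,6-diene-3,5-diol
Product: 10 (1Z,3S,5S,6Z)-3,5-bis{[tert-butyl(dimethyl)silyl]oxy}-1,7-diiodo-2,6-dimethylhepta-1,6-diene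
Conditions: TBSOTf, 2,6-lutidine, CH2Cl2, 0 °C
Reagents that add atoms: tert-butyldimethylsilyl trifluoromethanesulfonate CC(C)(C)[Si](C)(C)OS(=O)(=O)C(F)(F)F
Why: Silyl triflate silylation should protect both hindered allylic alcohols without touching the alkenyl iodides.

Step 8
Reactants: 11 dimethyl (S)-malate; 12 tert-butyl bromoacetate
Product: 14 dimethyl (2S,3R)-3-(2-tert-butoxy-2-oxoethyl)-2-hydroxybutanedioate, via dilithium alkoxide enolate 13 (not isolated)
Conditions: LiN(SiMe3)2 (2.1 equiv), THF, −78 → −20 °C; then 12, −78 → −10 °C; chromatography removes the minor diastereomer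
Reagents that add atoms: none
Why: Fráter–Seebach alkylation of the chelated malate dianion takes place on the enolate face anti to the alkoxide-bearing carbon, which sets C7 (3R in malate numbering) from the existing (S)-carbinol.

Step 9
Reactants: 14 dimethyl (2S,3R)-3-(2-tert-butoxy-2-oxoethyl)-2-hydroxybutanedioate
Product: 16 (3aR,6aS)-3a,6a-dihydrofuro[3,4-b]furan-2,4,6(3H)-trione (cis-fused lactone anhydride), via lactone diacid 15 (not isolated)
Conditions: 6 M HCl, reflux; evaporate; then Ac2O, 60 °C
Reagents that add atoms: water O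
Why: Acid hydrolysis of the three esters gives the hydroxy triacid, which closes to the γ-lactone, and acetic anhydride then dehydrates the cis-1,2-diacid to the cyclic anhydride, a closure open only to the cis isomer that malate alkylation delivers.

Step 10
Reactants: 16 cis-fused lactone anhydride
Product: 17 (2S,3R)-2-(tert-butoxycarbonyl)-5-oxooxolane-3-carboxylic acid
Conditions: t-BuOH, DMAP (cat.), THF, 40 °C
Reagents that add atoms: tert-butanol CC(C)(C)O
Why: DMAP-catalysed alcoholysis of an unsymmetrical cyclic anhydride should occur at the carbonyl on C6, activated by the α-oxygen as in O-acylmalic anhydrides, leaving the C8 carboxyl free and masking the C6 carboxyl as an ester too hindered to lactonise onto a later C8 hydroxyl.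

Step 11
Reactants: 17 (2S,3R)-2-(tert-butoxycarbonyl)-5-oxooxolane-3-carboxylic acid
Product: 18 tert-butyl (2S,3S)-3-(hydroxymethyl)-5-oxooxolane-2-carboxylate
Conditions: BH3·SMe2, THF, 0 °C → rt; MeOH
Reagents that add atoms: none
Why: Borane reduces a carboxylic acid chemoselectively in the presence of a lactone and a tert-butyl ester.

Step 12
Reactants: 18 tert-butyl (2S,3S)-3-(hydroxymethyl)-5-oxooxolane-2-carboxylate
Product: 19 tert-butyl (2S,3R)-3-formyl-5-oxooxolane-2-carboxylate
Conditions: Dess–Martin periodinane, NaHCO3, CH2Cl2, 0 °C; used crude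
Reagents that add atoms: none
Why: Buffered Dess–Martin oxidation gives the aldehyde under conditions mild enough to keep the epimerisable C7 centre.

Step 13
Reactants: 19 tert-butyl (2S,3R)-3-formyl-5-oxooxolane-2-carboxylate; 10 bis(Z-iodoalkene) bis-silyl ether (threefold excess, surplus recovered)
Product: 20 tert-butyl (2S,3S)-3-[(1R,2Z,4S,6S,7Z)-4,6-bis{[tert-butyl(dimethyl)silyl]oxy}-1-hydroxy-8-iodo-3,7-dimethylocta-2,7-dien-1-yl]-5-oxooxolane-2-carboxylate
Conditions: CrCl2 (6 equiv), NiCl2 (2 mol %), DMSO/THF, rt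
Reagents that add atoms: none
Why: Nozaki–Hiyama–Kishi reaction, in which zerovalent nickel inserts into one of the two equivalent C–I bonds with retention of Z geometry and the alkenylchromium species adds to the aldehyde under neutral conditions; Felkin–Anh addition anti to the more substituted ring carbon C6 should favour the (8R) alcohol.

Step 14
Reactants: 20 Nozaki–Hiyama–Kishi adduct
Product: 22 (2S,3R)-3-[(1R,2Z,4S,6S,7Z)-4,6-bis{[tert-butyl(dimethyl)silyl]oxy}-8-iodo-3,7-dimethyl-1-[(triethylsilyl)oxy]octa-2,7-dien-1-yl]-5-oxooxolane-2-carboxylic acid, via triethylsilyl ester 21 (not isolated)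
Conditions: TESOTf (4 equiv), 2,6-lutidine, CH2Cl2, −78 → 20 °C; then pH 7 buffer, THF
Reagents that add atoms: triethylsilyl trifluoromethanesulfonate CC[Si](CC)(CC)OS(=O)(=O)C(F)(F)F
Why: The silyl triflate silylates the C8 hydroxyl and, in excess, converts the tert-butyl ester into the silyl ester with loss of isobutene (known silyl triflate cleavage of tert-butyl esters), and the silyl ester alone hydrolyses on buffered work-up.

Step 15
Reactants: 22 lactone acid; 23 N-hydroxyphthalimide
Product: 24 1,3-dioxoisoindolin-2-yl (2S,3R)-3-[(1R,2Z,4S,6S,7Z)-4,6-bis{[tert-butyl(dimethyl)silyl]oxy}-8-iodo-3,7-dimethyl-1-[(triethylsilyl)oxy]octa-2,7-dien-1-yl]-5-oxooxolane-2-carboxylate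
Conditions: DIC, DMAP (cat.), CH2Cl2, 0 °C → rt
Reagents that add atoms: none
Why: Carbodiimide (Steglich-type) esterification gives the redox-active ester, and any C6 epimerisation is without consequence because step 16 erases that centre.

Step 16
Reactants: 24 seco redox-active ester with (Z)-iodoalkene
Product: 25 (3aR,4R,5Z,7S,9S,10Z,11aS)-7,9-bis{[tert-butyl(dimethyl)silyl]oxy}-6,10-dimethyl-4-[(triethylsilyl)oxy]-3a,4,7,8,9,11a-hexahydrocyclodeca[b]furan-2(3H)-one
Conditions: NiCl2(dme) (30 mol %), 2,2'-bipyridine (30 mol %), AgNO3 (30 mol %), LiCl, DMF, 24 added slowly to 2 mM, Mg anode, RVC cathode, constant current, rt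
Reagents that add atoms: none
Why: Proposed new method: zerovalent nickel–bipyridine formed at the cathode inserts into the C5–I bond with retention of the Z geometry, while reduction of the N-acyloxyphthalimide releases phthalimide anion and CO2 and leaves a planar, oxygen-stabilised radical at C6 of the lactone ring; the divalent alkenylnickel traps this radical and reductive elimination from trivalent nickel forms C5–C6. The closest known reaction is the intermolecular nickel-electrocatalytic decarboxylative alkenylation of redox-active esters with alkenyl halides, which has not been used to close a medium ring. The ten-membered carbocycle closes end to end at the reductive elimination through an eleven-membered nickelacycle, the two Z-trisubstituted alkenes bending the C1–C5 arm back toward C6. The new C6 stereocentre is set by the neighbouring C7 centre, because the five-membered-ring radical bonds on the face anti to the C7 side chain, which gives the trans-fused lactone whichever C6 epimer of 24 is used. The step needs intramolecular capture to outrun hydrogen abstraction, dimerisation and protodeiodination, which high dilution with slow addition and the lack of any 5-exo or 6-exo cyclisation path for the C6 radical (C9=C10 offers only 4-exo or 5-endo closure) should secure.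

Step 17
Reactants: 25 ten-membered trans-fused lactone
Product: 27 3-[(dimethylamino)methyl] derivative of 25 (C11 epimers, otherwise 3aR,4R,5Z,7S,9S,10Z,11aS), via lithium lactone enolate 26 (not isolated)
Conditions: LiN(iPr)2, THF, −78 °C; then CH2=NMe2+ I−, −78 → 0 °C
Reagents that add atoms: Eschenmoser's salt C=[N+](C)C.[I-]
Why: Mannich reaction of the lactone lithium enolate with the preformed iminium salt, where C11 carries the only acidic protons and the enolate has no β-leaving group.

Step 18
Reactants: 27 Mannich base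
Product: 29 (3aR,4R,5Z,7S,9S,10Z,11aS)-7,9-bis{[tert-butyl(dimethyl)silyl]oxy}-6,10-dimethyl-3-methylidene-4-[(triethylsilyl)oxy]-3a,4,7,8,9,11a-hexahydrocyclodeca[b]furan-2(3H)-one, via trimethylammonium iodide 28 (not isolated)
Conditions: MeI, MeOH, rt; then NaHCO3 aq, CH2Cl2
Reagents that add atoms: none
Why: Exhaustive N-methylation followed by base-induced β-elimination of trimethylamine (Hofmann-type, E1cB) should give the exocyclic C11=C13 alkene.

Step 19
Reactants: 29 α-methylene lactone tris-silyl ether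
Product: 30 (3aS,4R,5Z,7S,9S,10Z,11aS)-7,9-bis{[tert-butyl(dimethyl)silyl]oxy}-4-hydroxy-6,10-dimethyl-3-methylidene-3a,4,7,8,9,11a-hexahydrocyclodeca[b]furan-2(3H)-one
Conditions: PPTS, MeOH/CH2Cl2, 0 °C
Reagents that add atoms: none
Why: Acid-catalysed methanolysis cleaves the triethylsilyl ether much faster than the two bulkier tert-butyldimethylsilyl ethers (the 3a descriptor changes by priority only).

Step 20
Reactants: 30 C8 alcohol; 31 angelic acid
Product: 32 (3aR,4R,5Z,7S,9S,10Z,11aS)-7,9-bis{[tert-butyl(dimethyl)silyl]oxy}-6,10-dimethyl-3-methylidene-2-oxo-2,3,3a,4,7,8,9,11a-octahydrocyclodeca[b]furan-4-yl (2Z)-2-methylbut-2-enoate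
Conditions: 31, 2,4,6-trichlorobenzoyl chloride, Et3N, toluene, rt; then 30, 75 °C
Reagents that add atoms: none
Why: Yamaguchi-type esterification through the mixed anhydride of angelic acid, run without DMAP so that reversible conjugate addition to the acyl donor cannot isomerise the Z double bond to the tiglate.

Step 21
Reactants: 32 angelate bis-silyl ether
Product: 33 CNP0152559.1, (3aR,4R,5Z,7S,9S,10Z,11aS)-7,9-dihydroxy-6,10-dimethyl-3-methylidene-2-oxo-2,3,3a,4,7,8,9,11a-octahydrocyclodeca[b]furan-4-yl (2Z)-2-methylbut-2-enoate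
Conditions: HF·pyridine, pyridine, THF, 0 °C → rt
Reagents that add atoms: none
Why: Buffered fluoride desilylation removes both silyl ethers under non-basic conditions that should leave the angelate, the α-methylene lactone and the allylic alcohols intact.

**Compound list**

1 | prop-2-yn-1-ol | C#CCO | starting material
2 | 4-chlorobut-2-yn-1-ol | OCC#CCCl | starting material
3 | hepta-2,5-diyne-1,7-diol | OCC#CCC#CCO | intermediate
4 | (2E,5E)-hepta-2,5-diene-1,7-diol | OC/C=C/C/C=C/CO | intermediate
5 | (2S,3S,5S,6S)-2,3:5,6-diepoxyheptane-1,7-diol | OC[C@@H]1O[C@H]1C[C@@H]1O[C@H]1CO | intermediate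
6 | (2R,3S,5S,6R)-1,7-dichloro-2,3:5,6-diepoxyheptane | ClC[C@@H]1O[C@H]1C[C@@H]1O[C@H]1CCl | intermediate
7 | (3S,5S)-hepta-1,6-diyne-3,5-diol | C#C[C@@H](O)C[C@H](O)C#C | intermediate
8 | bis(alkenylmagnesium) dialkoxide from 7 (not isolated) | Br[Mg]/C=C(/C)[C@@H](O[Mg]Br)C[C@H](O[Mg]Br)/C(C)=C\[Mg]Br | intermediate
9 | (1Z,3S,5S,6Z)-1,7-diiodo-2,6-dimethylhepta-1,6-diene-3,5-diol | I/C=C(/C)[C@@H](O)C[C@H](O)/C(C)=C\I | intermediate
10 | (1Z,3S,5S,6Z)-3,5-bis{[tert-butyl(dimethyl)silyl]oxy}-1,7-diiodo-2,6-dimethylhepta-1,6-diene | I/C=C(/C)[C@@H](O[Si](C)(C)C(C)(C)C)C[C@H](O[Si](C)(C)C(C)(C)C)/C(C)=C\I | intermediate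
11 | dimethyl (S)-malate | COC(=O)C[C@H](O)C(=O)OC | starting material
12 | tert-butyl bromoacetate | CC(C)(C)OC(=O)CBr | starting material
13 | dilithium alkoxide enolate of 11 (not isolated) | COC(=O)[C@@H](O[Li])C=C(O[Li])OC | intermediate
14 | dimethyl (2S,3R)-3-(2-tert-butoxy-2-oxoethyl)-2-hydroxybutanedioate | COC(=O)[C@H](CC(=O)OC(C)(C)C)[C@H](O)C(=O)OC | intermediate
15 | (2S,3R)-5-oxooxolane-2,3-dicarboxylic acid (lactone diacid, not isolated) | OC(=O)[C@@H]1CC(=O)O[C@@H]1C(=O)O | intermediate
16 | (3aR,6aS)-3a,6a-dihydrofuro[3,4-b]furan-2,4,6(3H)-trione | O=C1C[C@H]2C(=O)OC(=O)[C@H]2O1 | intermediate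
17 | (2S,3R)-2-(tert-butoxycarbonyl)-5-oxooxolane-3-carboxylic acid | OC(=O)[C@@H]1CC(=O)O[C@@H]1C(=O)OC(C)(C)C | intermediate
18 | tert-butyl (2S,3S)-3-(hydroxymethyl)-5-oxooxolane-2-carboxylate | OC[C@@H]1CC(=O)O[C@@H]1C(=O)OC(C)(C)C | intermediate
19 | tert-butyl (2S,3R)-3-formyl-5-oxooxolane-2-carboxylate | O=C[C@@H]1CC(=O)O[C@@H]1C(=O)OC(C)(C)C | intermediate
20 | tert-butyl (2S,3S)-3-[(1R,2Z,4S,6S,7Z)-4,6-bis{[tert-butyl(dimethyl)silyl]oxy}-1-hydroxy-8-iodo-3,7-dimethylocta-2,7-dien-1-yl]-5-oxooxolane-2-carboxylate | I/C=C(/C)[C@@H](O[Si](C)(C)C(C)(C)C)C[C@H](O[Si](C)(C)C(C)(C)C)/C(C)=C\[C@@H](O)[C@@H]1CC(=O)O[C@@H]1C(=O)OC(C)(C)C | intermediate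
21 | triethylsilyl ester of 22 (not isolated) | I/C=C(/C)[C@@H](O[Si](C)(C)C(C)(C)C)C[C@H](O[Si](C)(C)C(C)(C)C)/C(C)=C\[C@@H](O[Si](CC)(CC)CC)[C@@H]1CC(=O)O[C@@H]1C(=O)O[Si](CC)(CC)CC | intermediate
22 | (2S,3R)-3-[(1R,2Z,4S,6S,7Z)-4,6-bis{[tert-butyl(dimethyl)silyl]oxy}-8-iodo-3,7-dimethyl-1-[(triethylsilyl)oxy]octa-2,7-dien-1-yl]-5-oxooxolane-2-carboxylic acid | I/C=C(/C)[C@@H](O[Si](C)(C)C(C)(C)C)C[C@H](O[Si](C)(C)C(C)(C)C)/C(C)=C\[C@@H](O[Si](CC)(CC)CC)[C@@H]1CC(=O)O[C@@H]1C(=O)O | intermediate
23 | N-hydroxyphthalimide | ON1C(=O)c2ccccc2C1=O | starting material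
24 | 1,3-dioxoisoindolin-2-yl ester of 22 (seco redox-active ester) | I/C=C(/C)[C@@H](O[Si](C)(C)C(C)(C)C)C[C@H](O[Si](C)(C)C(C)(C)C)/C(C)=C\[C@@H](O[Si](CC)(CC)CC)[C@@H]1CC(=O)O[C@@H]1C(=O)ON1C(=O)c2ccccc2C1=O | intermediate
25 | (3aR,4R,5Z,7S,9S,10Z,11aS)-7,9-bis{[tert-butyl(dimethyl)silyl]oxy}-6,10-dimethyl-4-[(triethylsilyl)oxy]-3a,4,7,8,9,11a-hexahydrocyclodeca[b]furan-2(3H)-one | C1C(=O)O[C@H]2/C=C(/C)[C@@H](O[Si](C)(C)C(C)(C)C)C[C@H](O[Si](C)(C)C(C)(C)C)/C(C)=C\[C@@H](O[Si](CC)(CC)CC)[C@H]12 | intermediate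
26 | lithium enolate of 25 (not isolated) | C1=C(O[Li])O[C@H]2/C=C(/C)[C@@H](O[Si](C)(C)C(C)(C)C)C[C@H](O[Si](C)(C)C(C)(C)C)/C(C)=C\[C@@H](O[Si](CC)(CC)CC)[C@H]12 | intermediate
27 | 3-[(dimethylamino)methyl] derivative of 25 (C11 epimers) | CN(C)CC1C(=O)O[C@H]2/C=C(/C)[C@@H](O[Si](C)(C)C(C)(C)C)C[C@H](O[Si](C)(C)C(C)(C)C)/C(C)=C\[C@@H](O[Si](CC)(CC)CC)[C@H]12 | intermediate
28 | trimethylammonium iodide of 27 (not isolated) | C[N+](C)(C)CC1C(=O)O[C@H]2/C=C(/C)[C@@H](O[Si](C)(C)C(C)(C)C)C[C@H](O[Si](C)(C)C(C)(C)C)/C(C)=C\[C@@H](O[Si](CC)(CC)CC)[C@H]12.[I-] | intermediate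
29 | (3aR,4R,5Z,7S,9S,10Z,11aS)-7,9-bis{[tert-butyl(dimethyl)silyl]oxy}-6,10-dimethyl-3-methylidene-4-[(triethylsilyl)oxy]-3a,4,7,8,9,11a-hexahydrocyclodeca[b]furan-2(3H)-one | C=C1C(=O)O[C@H]2/C=C(/C)[C@@H](O[Si](C)(C)C(C)(C)C)C[C@H](O[Si](C)(C)C(C)(C)C)/C(C)=C\[C@@H](O[Si](CC)(CC)CC)[C@H]12 | intermediate
30 | (3aS,4R,5Z,7S,9S,10Z,11aS)-7,9-bis{[tert-butyl(dimethyl)silyl]oxy}-4-hydroxy-6,10-dimethyl-3-methylidene-3a,4,7,8,9,11a-hexahydrocyclodeca[b]furan-2(3H)-one | C=C1C(=O)O[C@H]2/C=C(/C)[C@@H](O[Si](C)(C)C(C)(C)C)C[C@H](O[Si](C)(C)C(C)(C)C)/C(C)=C\[C@@H](O)[C@H]12 | intermediate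
31 | angelic acid, (2Z)-2-methylbut-2-enoic acid | C/C=C(/C)C(=O)O | starting material
32 | 7,9-bis-O-(tert-butyldimethylsilyl) derivative of the target | C=C1C(=O)O[C@H]2/C=C(/C)[C@@H](O[Si](C)(C)C(C)(C)C)C[C@H](O[Si](C)(C)C(C)(C)C)/C(C)=C\[C@@H](OC(=O)/C(C)=C\C)[C@H]12 | intermediate
33 | CNP0152559.1 | C=C1C(=O)O[C@H]2/C=C(/C)[C@@H](O)C[C@H](O)/C(C)=C\[C@@H](OC(=O)/C(C)=C\C)[C@H]12 | target

**Step count**

Total steps: 21. Longest linear sequence: 16 steps (steps 1–7, then 13–21).

**Steps most likely to fail and fallbacks**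

Step 16 (proposed ring closure). The C6 radical may be quenched by hydrogen abstraction or couple between molecules before the alkenylnickel end of the same chain reaches it, or the tether may override the anti preference at C6. The fallback uses only known reactions, sets out from 18 and 10 and returns at 25; it forms C5–C6 between two molecules and closes the ring at C8–C9 instead. Alcohol 18 is treated with TESOTf and 2,6-lutidine to give the triethylsilyl ether triethylsilyl ester F1, and buffered hydrolysis gives the acid, (2S,3S)-5-oxo-3-{[(triethylsilyl)oxy]methyl}oxolane-2-carboxylic acid F2. Coupling with 23 and DIC gives the redox-active ester F3. Intermolecular nickel-electrocatalytic decarboxylative alkenylation of F3 with excess 10 (NiCl2(dme), 2,2'-bipyridine, AgNO3, Mg anode, RVC cathode, DMF) should give the trans-disubstituted lactone F4, bonded anti to the C7 substituent and still carrying the second Z-iodoalkene. Selective methanolysis of the primary silyl ether (PPTS, MeOH) gives the primary alcohol F5, and Dess–Martin oxidation gives the aldehyde F6. An intramolecular Nozaki–Hiyama–Kishi reaction (CrCl2, NiCl2 cat., DMSO/THF, high dilution), a known way to close ten-membered carbocycles, would give the macrocyclic C8 alcohol F7; its C8 configuration would rest on macrocyclic control and would have to be checked. Silylation of F7 with TESOTf and 2,6-lutidine returns 25.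

Step 13. Facial selectivity at C8 may be weak, C7 may epimerise in aldehyde 19 before addition, and the new alkoxide may migrate onto a neighbouring carbonyl. The fallback sets out from 20 obtained as a mixture of C8 epimers and returns to 20 as a single epimer; the stereocentre is set by reduction and not by addition. The epimer mixture is oxidised with Dess–Martin periodinane to the Z-enone F8, which is reduced under reagent control with (R)-2-methyl-CBS-oxazaborolidine and BH3·SMe2 at low temperature, the alkenyl group acting as the large substituent, to deliver the (8R) alcohol 20.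

Step 20. The angeloyl donor may isomerise to the tigloyl (E) isomer during activation, or the hindered C8 hydroxyl may not be acylated. The fallback sets out from 30 and returns at 32; it builds the Z double bond on the ester after acylation. Alcohol 30 is esterified with 2-[bis(2,2,2-trifluoroethoxy)phosphoryl]propanoic acid (DIC, DMAP) to give the phosphonate ester F9, and Still–Gennari olefination with acetaldehyde (KN(SiMe3)2, 18-crown-6, THF, −78 °C) should give the Z-trisubstituted enoate, that is the angelate 32.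

Further compounds
F1 | step 16 | triethylsilyl (2S,3S)-5-oxo-3-{[(triethylsilyl)oxy]methyl}oxolane-2-carboxylate | CC[Si](CC)(CC)OC[C@@H]1CC(=O)O[C@@H]1C(=O)O[Si](CC)(CC)CC
F2 | step 16 | (2S,3S)-5-oxo-3-{[(triethylsilyl)oxy]methyl}oxolane-2-carboxylic acid | CC[Si](CC)(CC)OC[C@@H]1CC(=O)O[C@@H]1C(=O)O
F3 | step 16 | 1,3-dioxoisoindolin-2-yl ester of F2 | CC[Si](CC)(CC)OC[C@@H]1CC(=O)O[C@@H]1C(=O)ON1C(=O)c2ccccc2C1=O
F4 | step 16 | trans lactone with C5–C6 formed, C8 triethylsilyl ether and remaining (Z)-C9 iodide | C1C(=O)O[C@@H](/C=C(/C)[C@@H](O[Si](C)(C)C(C)(C)C)C[C@H](O[Si](C)(C)C(C)(C)C)/C(C)=C\I)[C@@H]1CO[Si](CC)(CC)CC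
F5 | step 16 | primary C8 alcohol from F4 | C1C(=O)O[C@@H](/C=C(/C)[C@@H](O[Si](C)(C)C(C)(C)C)C[C@H](O[Si](C)(C)C(C)(C)C)/C(C)=C\I)[C@@H]1CO
F6 | step 16 | C8 aldehyde from F5 | C1C(=O)O[C@@H](/C=C(/C)[C@@H](O[Si](C)(C)C(C)(C)C)C[C@H](O[Si](C)(C)C(C)(C)C)/C(C)=C\I)[C@@H]1C=O
F7 | step 16 | macrocyclic C8 alcohol (25 without the triethylsilyl group) | C1C(=O)O[C@H]2/C=C(/C)[C@@H](O[Si](C)(C)C(C)(C)C)C[C@H](O[Si](C)(C)C(C)(C)C)/C(C)=C\[C@@H](O)[C@H]12
F8 | step 13 | C8 ketone (Z-enone) from 20 | I/C=C(/C)[C@@H](O[Si](C)(C)C(C)(C)C)C[C@H](O[Si](C)(C)C(C)(C)C)/C(C)=C\C(=O)[C@@H]1CC(=O)O[C@@H]1C(=O)OC(C)(C)C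
F9 | step 20 | C8 2-[bis(2,2,2-trifluoroethoxy)phosphoryl]propanoate of 30 (either epimer at the phosphonate carbon) | C=C1C(=O)O[C@H]2/C=C(/C)[C@@H](O[Si](C)(C)C(C)(C)C)C[C@H](O[Si](C)(C)C(C)(C)C)/C(C)=C\[C@@H](OC(=O)C(C)P(=O)(OCC(F)(F)F)OCC(F)(F)F)[C@H]12
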